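The target is gallocatechin-(4α→8)-epicatechin. Everything rests on disconnecting C4–C4a of the upper pyran ring C while the interflavan C4–C8' bond is already in place. C4 is doubly benzylic: ionised next to lower ring D, its cation is stabilised by the oxygens on C7', C8a' and C5', while upper ring A, a symmetric 3,5-dibenzyloxyphenyl ether hung on O1, offers two equivalent ortho carbons. One Friedel–Crafts closure therefore forms C4–C4a, completes ring C and sets C4 trans to the C3 hydroxyl. The precursor is an open-chain 1-methoxy-1-aryl-3-aryloxy-3-arylpropan-2-ol that carries the whole epicatechin unit and is assembled from an organocatalytic epoxy aldehyde, an aryllithium and a phenol.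

Key step: step 8

Remark: flavan numbering is used throughout, unprimed for the gallocatechin unit (rings A benzo, B trihydroxyphenyl, C pyran) and primed for the epicatechin unit (rings D benzo, E catechol, F pyran); 3,4,5-tris(benzyloxy)benzaldehyde, the formyl ylide, 3,5-bis(benzyloxy)phenol and (−)-epicatechin are taken as commercial.

Step 1
Reactants: 1 3,4,5-tris(benzyloxy)benzaldehyde; 2 (triphenylphosphoranylidene)acetaldehyde
Product: 3 (E)-3-[3,4,5-tris(benzyloxy)phenyl]prop-2-enal
Conditions: 2 (1.15 equiv), toluene, 90 °C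
Reagents that add atoms: none
Why: Wittig olefination with the stabilised formyl ylide should give the E-enal, and keeping the ylide close to one equivalent limits a second homologation.

Step 2
Reactants: 3 (E)-3-[3,4,5-tris(benzyloxy)phenyl]prop-2-enal
Product: 4 (2R,3S)-3-[3,4,5-tris(benzyloxy)phenyl]oxirane-2-carbaldehyde (trans)
Conditions: (R)-2-[bis(3,5-bis(trifluoromethyl)phenyl)(trimethylsilyloxy)methyl]pyrrolidine (10 mol %), 35% aq. H2O2 (1.3 equiv), CH2Cl2, rt
Reagents that add atoms: hydrogen peroxide OO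
Why: Iminium–enamine organocatalytic epoxidation with a diarylprolinol silyl ether: in the E,s-trans iminium ion the (R)-catalyst shields the Si face of the β-carbon, hydroperoxide adds to the Re face to set C3 as S, and the resulting enamine closes onto the O–O bond to give the trans epoxide with C2 as R.

Step 3
Reactants: 5 (−)-epicatechin
Product: 6 5,7,3',4'-tetra-O-benzyl-(−)-epicatechin
Conditions: BnBr (4.4 equiv), K2CO3, DMF, 0 °C to rt
Reagents that add atoms: benzyl bromide BrCc1ccccc1
Why: Williamson etherification in which K2CO3 deprotonates only the four phenols, so the secondary alcohol stays free and neither stereocentre is touched.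

Step 4
Reactants: 6 5,7,3',4'-tetra-O-benzyl-(−)-epicatechin
Product: 7 3,5,7,3',4'-penta-O-benzyl-(−)-epicatechin
Conditions: NaH, BnBr, n-Bu4NI (cat.), THF/DMF, 0 °C to rt
Reagents that add atoms: benzyl bromide BrCc1ccccc1
Why: Williamson etherification of the secondary alkoxide; with every phenol capped the base cannot open ring F through a quinone methide, so C2' and C3' keep their configuration.

Step 5
Reactants: 7 3,5,7,3',4'-penta-O-benzyl-(−)-epicatechin
Product: 8 8-bromo-3,5,7,3',4'-penta-O-benzyl-(−)-epicatechin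
Conditions: NBS (1.0 equiv), CH2Cl2, −78 to 0 °C
Reagents that add atoms: N-bromosuccinimide O=C1CCC(=O)N1Br
Why: Electrophilic aromatic bromination, which for benzyl-protected flavan-3-ols is known to prefer C8' of ring D over C6' at low temperature.

Step 6
Reactants: 8 8-bromo-3,5,7,3',4'-penta-O-benzyl-(−)-epicatechin; 4 (2R,3S)-3-[3,4,5-tris(benzyloxy)phenyl]oxirane-2-carbaldehyde
Product: 11 8-{methoxy[(2R,3S)-3-(3,4,5-tris(benzyloxy)phenyl)oxiran-2-yl]methyl}-3,5,7,3',4'-penta-O-benzyl-(−)-epicatechin (both epimers at the methoxy carbon), via aryllithium 9 (not isolated), via lithium alkoxide 10 (not isolated)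
Conditions: 8 (1.2 equiv), t-BuLi (2.4 equiv), THF, −78 °C; 4, −78 °C; MeOTf (1.5 equiv), −78 to −40 °C; Et3N, MeOH quench
Reagents that add atoms: methyl trifluoromethanesulfonate COS(=O)(=O)C(F)(F)F
Why: Bromine–lithium exchange, 1,2-addition of the aryllithium to the aldehyde and O-methylation of the lithium alkoxide at low temperature, before it can attack the neighbouring epoxide in a Payne-type shift; the new carbinol centre forms as a mixture, which does not matter because this carbon is ionised in step 8.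

Step 7
Reactants: 11 methyl ether epoxide (both epimers); 12 3,5-bis(benzyloxy)phenol
Product: 13 (1RS,2S,3R)-3-[3,5-bis(benzyloxy)phenoxy]-1-methoxy-1-(3,5,7,3',4'-penta-O-benzyl-(−)-epicatechin-8-yl)-3-[3,4,5-tris(benzyloxy)phenyl]propan-2-ol
Conditions: 12 (3 equiv), Cs2CO3 (0.3 equiv), DMF, 70 °C
Reagents that add atoms: none
Why: SN2 opening of the aryl epoxide by the phenoxide (Williamson-type, as in known phenoxide openings of 3-arylglycidol derivatives) at the benzylic carbon, which is activated and unhindered while the other epoxide carbon is shielded by its branched neighbour, with inversion that sets the future C2 as R; cesium phenoxide in DMF favours O- over C-alkylation.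

Step 8
Reactants: 13 (1RS,2S,3R)-3-[3,5-bis(benzyloxy)phenoxy]-1-methoxy-1-(penta-O-benzylepicatechin-8-yl)-3-[3,4,5-tris(benzyloxy)phenyl]propan-2-ol
Product: 15 5,7,3',4',5'-penta-O-benzylgallocatechin-(4α→8)-3,5,7,3',4'-penta-O-benzylepicatechin (2R,3S,4S in the upper unit; upper 3-OH free), via benzylic cation 14 (not isolated)
Conditions: BF3·OEt2 (0.3 equiv), CH2Cl2 (0.005 M), −78 to −40 °C; Et3N quench
Reagents that add atoms: none
Why: The Lewis acid ionises the C4 methyl ether (both C4 epimers converge) to a benzylic cation that is a quinone-methide-type oxocarbenium of ring D, and a nucleophilic ortho carbon of ring A attacks it in an intramolecular Friedel–Crafts alkylation, the released methanol–BF3 adduct carrying the acid on. The closest known reaction type is the acid-mediated cyclisation of 1-aryl-3-aryloxypropan-1-ols to 4-arylchromans, here with the polarity of the classical flavan-4-yl couplings reversed, since the cation sits on the lower-unit side of C4. Ring C closes in a 6-exo-trig mode with respect to the C4=C8' bond of the quinone-methide form, the ring A π bond being endocyclic. C4 is set by the stored C2 and C3 centres: A(1,3) strain against the ortho substituents of ring D puts H3 in the plane of the cation, the C2–O1 tether delivers ring A to one face only, and the chair-like transition state with the C2 aryl, C3 hydroxyl and C4 aryl all equatorial should give the 3,4-trans (4S) product, which is also the thermodynamic one. The step needs ring A (six-membered closure) to win over ring B (five-membered indane closure), over 1,2-hydride shift from C3 and over intermolecular arylation; the three oxygen donors and two equivalent ortho sites of ring A, the favourable ring size, low temperature and high dilution secure this.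

Step 9
Reactants: 15 deca-O-benzyl gallocatechin-(4α→8)-epicatechin
Product: 16 gallocatechin-(4α→8)-epicatechin (CNP0225927.3)
Conditions: H2 (1 atm), Pd(OH)2/C, THF/MeOH/H2O, rt
Reagents that add atoms: none
Why: Catalytic hydrogenolysis of the ten benzyl ethers, the standard last step for benzylated proanthocyanidins, under neutral conditions that should leave the acid-labile C4–C8' bond, the benzylic C2–O1 bonds and all stereocentres untouched.

Compound list
1 | 3,4,5-tris(benzyloxy)benzaldehyde | O=Cc1cc(OCc2ccccc2)c(OCc2ccccc2)c(OCc2ccccc2)c1 | starting material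
2 | (triphenylphosphoranylidene)acetaldehyde | O=CC=P(c1ccccc1)(c1ccccc1)c1ccccc1 | starting material
3 | (E)-3-[3,4,5-tris(benzyloxy)phenyl]prop-2-enal | O=C/C=C/c1cc(OCc2ccccc2)c(OCc2ccccc2)c(OCc2ccccc2)c1 | intermediate
4 | (2R,3S)-3-[3,4,5-tris(benzyloxy)phenyl]oxirane-2-carbaldehyde, trans | O=C[C@@H]1O[C@H]1c1cc(OCc2ccccc2)c(OCc2ccccc2)c(OCc2ccccc2)c1 | intermediate
5 | (−)-epicatechin, (2R,3R) | O[C@@H]1Cc2c(O)cc(O)cc2O[C@@H]1c1ccc(O)c(O)c1 | starting material
6 | 5,7,3',4'-tetra-O-benzyl-(−)-epicatechin | O[C@@H]1Cc2c(OCc3ccccc3)cc(OCc3ccccc3)cc2O[C@@H]1c1ccc(OCc2ccccc2)c(OCc2ccccc2)c1 | intermediate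
7 | 3,5,7,3',4'-penta-O-benzyl-(−)-epicatechin | c1ccccc1CO[C@@H]1Cc2c(OCc3ccccc3)cc(OCc3ccccc3)cc2O[C@@H]1c1ccc(OCc2ccccc2)c(OCc2ccccc2)c1 | intermediate
8 | 8-bromo-3,5,7,3',4'-penta-O-benzyl-(−)-epicatechin | c1ccccc1CO[C@@H]1Cc2c(OCc3ccccc3)cc(OCc3ccccc3)c(Br)c2O[C@@H]1c1ccc(OCc2ccccc2)c(OCc2ccccc2)c1 | intermediate
9 | 8-lithio-3,5,7,3',4'-penta-O-benzyl-(−)-epicatechin (not isolated) | c1ccccc1CO[C@@H]1Cc2c(OCc3ccccc3)cc(OCc3ccccc3)c([Li])c2O[C@@H]1c1ccc(OCc2ccccc2)c(OCc2ccccc2)c1 | intermediate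
10 | lithium alkoxide from addition of 9 to 4: lithium (penta-O-benzylepicatechin-8-yl)(trans-3-aryloxiran-2-yl)methanolate, oxirane configured as in 4, carbinol carbon both epimers (not isolated) | [Li]OC(c1c(OCc3ccccc3)cc(OCc3ccccc3)c2c1O[C@H](c1ccc(OCc3ccccc3)c(OCc3ccccc3)c1)[C@H](OCc1ccccc1)C2)[C@@H]1O[C@H]1c1cc(OCc2ccccc2)c(OCc2ccccc2)c(OCc2ccccc2)c1 | intermediate
11 | 8-{methoxy[(2R,3S)-3-(3,4,5-tris(benzyloxy)phenyl)oxiran-2-yl]methyl}-3,5,7,3',4'-penta-O-benzyl-(−)-epicatechin, trans oxirane configured as in 4, methoxy carbon both epimers | COC(c1c(OCc3ccccc3)cc(OCc3ccccc3)c2c1O[C@H](c1ccc(OCc3ccccc3)c(OCc3ccccc3)c1)[C@H](OCc1ccccc1)C2)[C@@H]1O[C@H]1c1cc(OCc2ccccc2)c(OCc2ccccc2)c(OCc2ccccc2)c1 | intermediate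
12 | 3,5-bis(benzyloxy)phenol | Oc1cc(OCc2ccccc2)cc(OCc2ccccc2)c1 | starting material
13 | (1RS,2S,3R)-3-[3,5-bis(benzyloxy)phenoxy]-1-methoxy-1-(penta-O-benzylepicatechin-8-yl)-3-[3,4,5-tris(benzyloxy)phenyl]propan-2-ol (propane C1, C2, C3 = future C4, C3, C2) | COC(c1c(OCc3ccccc3)cc(OCc3ccccc3)c2c1O[C@H](c1ccc(OCc3ccccc3)c(OCc3ccccc3)c1)[C@H](OCc1ccccc1)C2)[C@H](O)[C@@H](c1cc(OCc2ccccc2)c(OCc2ccccc2)c(OCc2ccccc2)c1)Oc1cc(OCc2ccccc2)cc(OCc2ccccc2)c1 | intermediate
14 | benzylic cation at C4 of 13 after loss of methoxide, as its methoxytrifluoroborate ion pair (not isolated) | CO[B-](F)(F)F.[CH+](c1c(OCc3ccccc3)cc(OCc3ccccc3)c2c1O[C@H](c1ccc(OCc3ccccc3)c(OCc3ccccc3)c1)[C@H](OCc1ccccc1)C2)[C@H](O)[C@@H](c1cc(OCc2ccccc2)c(OCc2ccccc2)c(OCc2ccccc2)c1)Oc1cc(OCc2ccccc2)cc(OCc2ccccc2)c1 | intermediate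
15 | 5,7,3',4',5'-penta-O-benzylgallocatechin-(4α→8)-3,5,7,3',4'-penta-O-benzylepicatechin; upper unit (2R,3S,4S) with free 3-OH, lower unit (2R,3R) | c1ccccc1COc1cc(OCc3ccccc3)c2c(c1)O[C@H](c1cc(OCc3ccccc3)c(OCc3ccccc3)c(OCc3ccccc3)c1)[C@@H](O)[C@@H]2c1c(OCc3ccccc3)cc(OCc3ccccc3)c2c1O[C@H](c1ccc(OCc3ccccc3)c(OCc3ccccc3)c1)[C@H](OCc1ccccc1)C2 | intermediate
16 | gallocatechin-(4α→8)-epicatechin: (2R,3S,4S)-4-[(2R,3R)-2-(3,4-dihydroxyphenyl)-3,5,7-trihydroxychroman-8-yl]-2-(3,4,5-trihydroxyphenyl)chroman-3,5,7-triol | Oc1cc(O)c2c(c1)O[C@H](c1cc(O)c(O)c(O)c1)[C@@H](O)[C@@H]2c1c(O)cc(O)c2c1O[C@H](c1ccc(O)c(O)c1)[C@H](O)C2 | target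

Total step count: 9. Longest linear sequence: 7 (steps 3, 4, 5, 6, 7, 8, 9 from (−)-epicatechin; the other branch, steps 1, 2, 6, 7, 8, 9, is 6).

Steps most likely to fail

1. Step 8. The closure may show poor face selectivity at C4, or the open cation may be diverted by hydride shift from C3, by closure onto ring B or by intermolecular arylation. The fallback replaces the free-cation closure by an anchimerically assisted one and sets out from 13. Acetylation (Ac2O, pyridine) should give the C3 acetate F1. With BF3·OEt2 in CH2Cl2 the acetate bridges C3–C4 as the more stable trans-disubstituted 1,3-dioxolan-2-ylium ion, which has no free cationic centre. Ring A can only open it at C4 anti to O3, which should give the 3,4-trans 3-O-acetyl deca-O-benzyl dimer F2. Methanolysis (K2CO3, MeOH) comes back to the route at 15.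

2. Step 7. The ambident phenoxide may alkylate through carbon, the epoxide may open at the wrong carbon, or an ionising opening may erode the configuration at the benzylic carbon. The fallback installs the aryl ether before the union, on the simple glycidol where benzylic opening by phenoxides is well precedented, and sets out from 4.
   - NaBH4 in MeOH should reduce 4 to the (2S,3S)-epoxy alcohol F3.
   - 12 with aqueous NaOH in t-BuOH at 70 °C should open F3 at C3 with inversion to the (2S,3R)-diol F4.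
   - TESCl and imidazole should give the bis(triethylsilyl) ether F5.
   - Swern oxidation (oxalyl chloride, DMSO, Et3N), which converts primary triethylsilyl ethers directly while secondary ones survive, should give the (2R,3R)-aldehyde F6.
   - Addition of aryllithium 9 (from 8 and t-BuLi as in step 6) at −78 °C and a methyl triflate quench should give the C3 silyl ether F7.
   - Bu4NF in THF comes back to the route at 13.

3. Step 2. Iminium turnover may be slow with the bulky, electron-rich enal, the enantiomeric purity may be insufficient, or the aryl epoxide may open hydrolytically in the aqueous peroxide medium. The fallback moves the epoxidation to the alcohol oxidation level and sets out from 3. Luche reduction (NaBH4, CeCl3·7H2O, MeOH) should give the (E)-allylic alcohol F8. Sharpless asymmetric epoxidation (Ti(OiPr)4, L-(+)-diisopropyl tartrate, t-BuOOH, 4 Å molecular sieves, CH2Cl2, −20 °C) should deliver oxygen under tartrate control to give the (2S,3S)-epoxy alcohol F3, the same compound that the fallback for step 7 reaches from 4. Swern oxidation comes back to the route at 4.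

Further compounds
F1 | step 8 | C3 acetate of 13: (1RS,2S,3R)-3-[3,5-bis(benzyloxy)phenoxy]-1-methoxy-1-(penta-O-benzylepicatechin-8-yl)-3-[3,4,5-tris(benzyloxy)phenyl]propan-2-yl acetate | COC(c1c(OCc3ccccc3)cc(OCc3ccccc3)c2c1O[C@H](c1ccc(OCc3ccccc3)c(OCc3ccccc3)c1)[C@H](OCc1ccccc1)C2)[C@H](OC(C)=O)[C@@H](c1cc(OCc2ccccc2)c(OCc2ccccc2)c(OCc2ccccc2)c1)Oc1cc(OCc2ccccc2)cc(OCc2ccccc2)c1
F2 | step 8 | 3-O-acetyl-5,7,3',4',5'-penta-O-benzylgallocatechin-(4α→8)-3,5,7,3',4'-penta-O-benzylepicatechin | c1ccccc1COc1cc(OCc3ccccc3)c2c(c1)O[C@H](c1cc(OCc3ccccc3)c(OCc3ccccc3)c(OCc3ccccc3)c1)[C@@H](OC(C)=O)[C@@H]2c1c(OCc3ccccc3)cc(OCc3ccccc3)c2c1O[C@H](c1ccc(OCc3ccccc3)c(OCc3ccccc3)c1)[C@H](OCc1ccccc1)C2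
F3 | step 7 | [(2S,3S)-3-(3,4,5-tris(benzyloxy)phenyl)oxiran-2-yl]methanol | OC[C@@H]1O[C@H]1c1cc(OCc2ccccc2)c(OCc2ccccc2)c(OCc2ccccc2)c1
F4 | step 7 | (2S,3R)-3-[3,5-bis(benzyloxy)phenoxy]-3-[3,4,5-tris(benzyloxy)phenyl]propane-1,2-diol | OC[C@H](O)[C@@H](c1cc(OCc2ccccc2)c(OCc2ccccc2)c(OCc2ccccc2)c1)Oc1cc(OCc2ccccc2)cc(OCc2ccccc2)c1
F5 | step 7 | 1,2-bis(triethylsilyl) ether of F4 | CC[Si](CC)(CC)OC[C@H](O[Si](CC)(CC)CC)[C@@H](c1cc(OCc2ccccc2)c(OCc2ccccc2)c(OCc2ccccc2)c1)Oc1cc(OCc2ccccc2)cc(OCc2ccccc2)c1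
F6 | step 7 | (2R,3R)-3-[3,5-bis(benzyloxy)phenoxy]-2-(triethylsilyloxy)-3-[3,4,5-tris(benzyloxy)phenyl]propanal | O=C[C@H](O[Si](CC)(CC)CC)[C@@H](c1cc(OCc2ccccc2)c(OCc2ccccc2)c(OCc2ccccc2)c1)Oc1cc(OCc2ccccc2)cc(OCc2ccccc2)c1
F7 | step 7 | C2 triethylsilyl ether of 13 (both epimers at the methoxy carbon) | COC(c1c(OCc3ccccc3)cc(OCc3ccccc3)c2c1O[C@H](c1ccc(OCc3ccccc3)c(OCc3ccccc3)c1)[C@H](OCc1ccccc1)C2)[C@H](O[Si](CC)(CC)CC)[C@@H](c1cc(OCc2ccccc2)c(OCc2ccccc2)c(OCc2ccccc2)c1)Oc1cc(OCc2ccccc2)cc(OCc2ccccc2)c1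
F8 | step 2 | (E)-3-[3,4,5-tris(benzyloxy)phenyl]prop-2-en-1-ol | OC/C=C/c1cc(OCc2ccccc2)c(OCc2ccccc2)c(OCc2ccccc2)c1
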